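The constants belong to no real substance, and the outcome is calculated.

The complex with three exchanged is the product wanted here, and two colleagues disagree on how much of it this flask holds at the end.

starting complex 1.0 M; gas 33 mM (held); time 2.5 d

    complex with one exchanged + incoming ligand ⇌ leaving ligand + complex with two exchanged (K1 = 52.5, k1 = 0.0213 /M/s)
    gas ⇌ incoming ligand, rate k2*(csat - [incoming ligand]) (k2 = 0.00377 /s, csat = 33 mM)
    complex with two exchanged + incoming ligand ⇌ leaving ligand + complex with three exchanged (K3 = 11, k3 = 0.00533 /M/s)
    starting complex + incoming ligand ⇌ leaving ligand + complex with one exchanged (K4 = 570, k4 = 0.00600 /M/s)

* the state of affairs at 2.5 d: stopped, and by what, or still going (forward and back rates have come level / all of the starting complex has reacted / it is still moving)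
* complex with three exchanged at 2.5 d, in percent of the starting complex charged
* amount of complex with three exchanged if the flask were left three thousand times as long, in percent of the starting complex charged

- at the start none of incoming ligand is dissolved
- the reaction counts as stopped when no species that holds the starting complex changes by six tenths of a point or more over the second half of the time
- run time (flask): 2.5 d

The first colleague points to the equilibrium constants 570, 52.5 and 11, each above one. The gas can deliver at most 0.448 M/h, which over 2.5 d comes to 26.9 M, more than the 3.00 M that three exchanges on the whole charge take. She therefore expects all of the starting complex to react and 100% of the charge to end as complex with three exchanged.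

I hold the second view. Each exchange puts one leaving ligand into the closed flask, so the back steps grow. At balance, every step obeys c(next complex)/c(previous complex) = K·c(incoming ligand)/c(leaving ligand).

I call the ratio c(incoming ligand)/c(leaving ligand) at balance the exchange ratio. For c(leaving ligand) I try 1.60 M, with c(incoming ligand) at 33 mM, which makes the ratio 0.0206. The three steps then stand at 11.8, 1.08 and 0.227. Multiplying these up the ladder and counting the exchanges gives 1.62 per complex, so the trial returns 1.62 M and nearly holds. The complex with three exchanged then comes to 10.2%.

With incoming ligand held at 33 mM, the first exchange is pseudo-first-order, c(starting complex) falling as exp(−k4·csat·t) with half-life 0.972 h. Delivering my leaving ligand at the constant top rate takes 3.57 h. Both are far shorter than 2.5 d, so I expect forward and back rates to have come level.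

The forecast gives forward and back rates have come level, 10.1% at the asked time and 10.1% for the flask left far longer, on the ground that “The leaving ligand stays trapped in the closed flask”.

The simulation gives forward and back rates have come level, 10.1% at the asked time and 10.1% left far longer.

In this flask, half of the conversion stood at 0.108 d, far earlier than 2.5 d, and the back turnover from two exchanged to one reached 99.1% of the forward one. With 1.61 M of leaving ligand, the exchange ratio puts c(three exchanged)/c(two exchanged) at 0.225, and the flask reads 0.225. The neighbour flask charged with 0.25 M shows one part of the first colleague's ending: less of the starting complex remains there, 0.45% against 3.6% in this flask. There 0.542 M of leaving ligand puts the same ratio at 0.669, the flask reads 0.669, and the complex with three exchanged reaches 33.6%.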